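## Structural features

The target is a fully substituted cyclohexane (C1–C6, six contiguous stereocentres). C1 carries a branched chain: a 1,1-disubstituted alkene at C7, then C8 (isobutyrate, S), C9, C10 (free hydroxyl, S, 1,3-anti to O8) and the tertiary carbinol C11. Numbering correction: C7 is the sp2 carbon bonded to C1, not the methylene carbon; the exocyclic =CH2 carbon is a separate atom, here C12, and it arrives after the ring work. On the ring, the C1 chain, the tertiary C4 hydroxyl and the C5 and C6 oxygens lie on one face (β); the C2 and C3 oxygens and the C4 methyl lie on the other (α). In the favoured chair the chain, O2, the methyl and O5 are equatorial, while O3, O4 and O6 are axial. The five ring oxygens all differ in role: isobutyrates on the two axial secondary oxygens (C3, C6), an acetate on C5, free hydroxyls at C2 and C4. Fragile points are the esters next to free hydroxyls (acyl shifts O3→O2, O6→O5, O8→O10 under base) and the allylic ester at C8, so late steps must be neutral or mildly acidic. The real difficulty is twofold: telling two cis-diols apart with the correct axial acylation around quaternary C4, and setting C8/C10, which the sp2 carbon C7 insulates from the ring. The key step exploits the 1,4-relationship of C1 and C4, which carry a carbon (C7) and an oxygen on the same face beside the C2/C3 cis-diol and the C4 methyl: the pattern of a dearomatised toluene whose diene termini are bridged by a C–O unit.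

## Logic of the disconnections

21 ⇒ 20. The O11–Si bond is cut last. A single silyl ether removed under buffered acidic fluoride is the only operation on the complete tetraester, so base-induced acyl shifts are avoided; the demand is that the tertiary silyl ether survives steps 11–14.

20 ⇒ 18 (through 19). The O3–acyl bond is cut and O2/O3 are tied to one orthoester carbon. The reason is that O3 is axial and O2 equatorial in a cis pair, the situation in which orthoester hydrolysis hands the acyl group to the axial oxygen. The forward step needs the chair to hold and no other diol able to chelate the reagent.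

18 ⇒ 17. The C2/C3 diol is returned to its acetonide, which has masked it since the first step; the forward hydrolysis must spare four esters and the silyl ether.

17 ⇒ 15 + 16. The O8–acyl bond and the C10–H bond are cut together, since both can come from 16 in one hydride-transfer event. This sets C10 anti to C8 and acylates O8 without a separate esterification; it demands a free β-hydroxy ketone and no competing carbonyl.

15 ⇒ 11 + 13 (13 ⇒ 12). The C8–C9 bond is cut as an aldol. It splits off the whole C9–C11 unit as a methyl ketone that can enolise on one side only; the forward step must choose the aldehyde face by reagent control because the ring cannot.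

11 ⇒ 10 ⇒ 9. The O5–acetyl bond is cut, then the O6–acyl bond is folded back into a C5/C6 orthoester. O6 is axial, O5 equatorial, so the same stereoelectronic opening applies, and the acetate is placed while O2 is still masked, which distinguishes O5 from O2.

9 ⇒ 8 ⇒ 7. The C7=C12 bond is cut (aldehyde α-methylenation) and the aldehyde is taken back to the ester. This must happen before any ring ester exists, because the hydride reduction would not spare them.

7 ⇒ 6. The C7–H bond is exchanged for the C7–O4 bond, giving a bridged α-alkoxy ester. The gain is that C1 and C4 become the cis bridgeheads of a bicycle and the C7 stereocentre becomes irrelevant; the forward step needs a selective reductive cleavage of the C–O bond α to the ester.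

6 ⇒ 5 ⇒ 4. The orthoester is removed and both C5–O and C6–O bonds are cut to the C5=C6 alkene. On the bicycle only one diol is free, so the orthoester is unambiguous, and the alkene has one open face.

4 ⇒ 2 + 3. The C1–C7 and C4–O bonds are cut in a hetero-[4+2] sense. This removes one ring and two stereocentres and leaves a diene that already holds C2, C3 and the C4 methyl; the forward step must be face- and regioselective.

2 ⇒ 1. The acetonide is removed to the enzymatically made cis-dihydrodiol, the source of absolute configuration.

## Other disconnections considered

Alternative 1: The cut is the C1–C6 ring bond, taken as C1=C6 of cyclohexene carboxylate A3. Its open-chain precursor, diene ester A2, would come from L-arabinose A1 with the acrylate unit installed by a Baylis–Hillman reaction at the aldehyde that becomes C2. The forward key step is ring-closing metathesis of A2 with a ruthenium carbene catalyst between the C6 vinyl group and the acrylate methylene.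
- In its favour: C2–C5, including quaternary C4, are in place before ring closure. O2, O3/O4 and O5 carry three different groups (silyl, benzyl, free), so on differentiation of the ring oxygens A3 is better than 4 and 5, where two cis-diols must be told apart later. Ring-closing metathesis to a six-membered enoate is at least as dependable mechanistically as a thermal hetero-cycloaddition.
- Against it here: A3 lacks both C1 and C6 as stereocentres. The enoate must take up H at C1 and O at C6 in a net anti sense (C7 and O6 cis), for which no single reliable operation is at hand. C7 is an ester carbon on the ring, so the C7(=C12)–C8 unit needs a ketone, a further C–C bond and a carbonyl methylenation. The benzyl ethers must later leave without touching C7=C12, and the Baylis–Hillman step sets C2 with little intrinsic control.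
- Comparison: the chosen plan obtains C1–C4 with absolute configuration in two steps from 1 and has the C1/C4 cis relationship by construction. Alternative 1 is ahead on oxygen differentiation and behind on step count and on the two centres it leaves open.

Alternative 2: The cut is the C2–C3 ring bond together with both C–O bonds at C2 and C3, leading to acyclic triene A4 (vinyl groups at C1 and C4, C5/C6 diol as acetonide from the chiral pool, acrylate on C1). The forward key step is ring-closing metathesis with a ruthenium carbene catalyst, then oxidation of the spent ruthenium in the same flask to an oxo species that syn-dihydroxylates the new alkene, giving A5.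
- In its favour: A5 holds all six ring stereocentres and the finished C7(=C12)–C8 acrylate, and its two diols arrive differentiated (C5/C6 acetonide, C2/C3 free). On these counts A5 is further advanced than 4, and the α-methylenation step disappears; this is better than the chosen plan. The one-flask construction is step-economic.
- Against it here: the burden moves to A4. C1 is a doubly allylic CH between acrylate and vinyl and is prone to slip into conjugation, and the quaternary C4 carbinol must be set in an open chain relative to C5/C6. The oxo-ruthenium oxidant is strong and can also attack the electron-poor acrylate alkene or over-oxidise the diol. Face selectivity at C2=C3 rests on two β allylic substituents steering the oxidant to the α face; this is of the same kind as the shielding used in step 3, but on a less rigid ring.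
- Comparison: the later problems (axial acylation, ester-to-enal conversion without ring esters present) are the same as in the chosen plan, so the two are equal there. Alternative 2 is shorter on paper if A4 is accessible; the chosen plan is preferred because C1–C4 come from one enzymatic step and one rigid cycloaddition.

Alternative 3: The cut is C1–C2 and C3–C4: the carbocycle is assembled from 6-methyl-2-pyrone A6 (C1, C4–C7 and the methyl) and 2,2-dimethyl-1,3-dioxole A7 (C2, C3 with their oxygens). The forward key step is an endo-selective [4+2] cycloaddition under high pressure, giving bridged lactone A8.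
- In its favour: A8 has the same 2-oxabicyclo[2.2.2]octene core as 4 with the same C1–C4 relationships and could be dihydroxylated in the same way, so it is equal on structure. Its bridge opens by simple acyl C–O cleavage instead of electron transfer, which is better than step 5. Both partners are cheap and achiral.
- Against it here: neither partner is chiral, so A8 would be racemic unless an enantioselective catalyst or a resolution is added, whereas 1 brings the absolute configuration. Simple 2-pyrones are sluggish dienes and their adducts tend to extrude CO2 on warming, hence the pressure equipment. In A8, C7 is the lactone carbonyl bound directly to C1, so after opening C1 is α to a carbonyl and epimerisable, and C8 is missing.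
- Comparison: step economy is comparable up to the bicycle and worse afterwards, because the C7(=C12)–C8 unit costs an extra C–C bond and a ketone methylenation, while 3 delivers C7 and C8 in one reagent.

Key step: step 2

## Route

Assumption (chemistry): trimethyl orthoisobutyrate and Ipc2BCl are used as purchased reagents, and 3 is cracked to the monomer immediately before use.

Compounds 4–6 are carried as C7 epimers and 6–9 as orthoester epimers; both elements vanish in steps 5 and 8.

Step 1
Reactants: 1 (1S,2R)-3-methylcyclohexa-3,5-diene-1,2-diol
Product: 2 (3aR,7aS)-2,2,4-trimethyl-3a,7a-dihydro-1,3-benzodioxole (acetonide of 1)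
Conditions: 2,2-dimethoxypropane, TsOH·H2O (cat.), acetone, 0 °C; Et3N quench
Reagents that add atoms: 2,2-dimethoxypropane, COC(C)(C)OC
Why: Acid-catalysed transketalisation of a cis-1,2-diol; the cis-fused dioxolane forms readily, no stereocentre is touched, and capping the diol suppresses dehydration to cresol.

Step 2
Reactants: 2 acetonide of 1; 3 ethyl glyoxylate
Product: 4 oxa-bridged cycloadduct (ethyl 2-oxabicyclo[2.2.2]oct-5-ene-3-carboxylate core: O–C7 bridge across C1 and C4 on the β face, methyl on C4, C2/C3 acetonide on the α face, C5=C6 alkene; both C7 epimers)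
Conditions: 3 (5 equiv, freshly cracked), toluene, 2,6-di-tert-butyl-4-methylphenol (cat.), 90 °C, sealed tube
Reagents that add atoms: none
Why: Concerted but asynchronous normal-demand hetero-[4+2] cycloaddition (oxo-Diels–Alder) between the s-cis-locked diene of 2 and the C=O of 3, in which bonding of the aldehyde carbon to C1 runs ahead of O–C4 bonding. The closest known reaction types are the thermal and Lewis-acid-promoted cycloadditions of glyoxylates with cyclohexa-1,3-dienes and the cycloadditions of arene cis-dihydrodiol acetonides with reactive dienophiles. One ring is closed, the six-membered dihydropyran C1–C7–O–C4–C5=C6, by suprafacial addition across both diene termini, which makes it a bridge over the carbocycle. C1 and C4 become stereocentres: the dienophile approaches the diene face opposite the dioxolane, so C7 and the oxygen end up β, and the bridge forces them to be cis to each other. C7 forms as an endo/exo mixture, which is tolerated because step 5 destroys this centre. The step needs π-facial selectivity and regioselectivity; the first comes from the acetonide shielding the α face, the second from the C4 methyl group, which raises the diene coefficient at C1 and stabilises positive charge at C4, so carbon bonds to C1 and oxygen to C4. Excess 3 and moderate temperature keep dimerisation and aromatisation of 2 in the background.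

Step 3
Reactants: 4 oxa-bridged cycloadduct
Product: 5 C5,C6-cis-diol of the bicycle (both hydroxyls β, syn to the O–C7 bridge)
Conditions: OsO4 (5 mol%), N-methylmorpholine N-oxide (1.5 equiv), acetone/H2O (4:1), rt
Reagents that add atoms: osmium tetroxide, O=[Os](=O)(=O)=O; N-methylmorpholine N-oxide, C[N+]1([O-])CCOCC1; water, O
Why: Catalytic syn-dihydroxylation (Upjohn conditions); the alkene face turned toward the C2/C3 bridge is covered by the dioxolane and its methyl groups, so OsO4 should add from the face of the O–C7 bridge, which sets C5 and C6 with both oxygens β.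

Step 4
Reactants: 5 C5,C6-cis-diol
Product: 6 C5/C6 cyclic methyl orthoisobutyrate of 5 (2-isopropyl-2-methoxy-1,3-dioxolane, both epimers at the orthoester carbon)
Conditions: Me2CHC(OMe)3 (3 equiv), PPTS (5 mol%), CH2Cl2, rt; Et3N quench
Reagents that add atoms: trimethyl orthoisobutyrate, CC(C)C(OC)(OC)OC
Why: Acid-catalysed orthoester exchange; only one diol is free on the bicycle, so there is no regiochemical choice, and the eclipsed cis-diol closes the dioxolane easily. The orthoester protects O5/O6 and stores the future C6 isobutyryl group.

Step 5
Reactants: 6 bicyclic orthoester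
Product: 7 ethyl ester of the ring-opened cyclohexane (β-CH2CO2Et on C1, C2/C3 α-acetonide, C4 β-OH and α-CH3, C5/C6 β-orthoisobutyrate)
Conditions: SmI2 (3 equiv), HMPA (10 equiv), MeOH (4 equiv), THF, 0 °C → rt; aq. NaHCO3 work-up
Reagents that add atoms: none
Why: SmI2 reduction of an α-alkoxy ester: electron transfer to the ester expels the α-alkoxide, a second electron gives the samarium enolate and MeOH protonates it. C7 ceases to be a stereocentre so both epimers converge, C1 and C4 are untouched, and the ring relaxes to the chair with the C1 arm equatorial.

Step 6
Reactants: 7 ethyl ester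
Product: 8 aldehyde (β-CH2CHO on C1, otherwise as 7)
Conditions: iBu2AlH (2.2 equiv), toluene, −78 °C; MeOH, then aq. potassium sodium tartrate
Reagents that add atoms: none
Why: Low-temperature half-reduction of an ester through the aluminium hemiacetal, which is stable at −78 °C; one equivalent is spent on the tertiary alkoxide, and the acetal and orthoester are inert to the hydride at this temperature.

Step 7
Reactants: 8 aldehyde
Product: 9 enal (C1 bears C7(=C12H2)–CHO, otherwise as 8)
Conditions: (CH3)2N=CH2 I (Eschenmoser's salt, 3 equiv), Et3N (5 equiv), CH2Cl2, rt
Reagents that add atoms: Eschenmoser's salt, C=[N+](C)C.[I-]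
Why: Mannich reaction of the aldehyde enol with the iminium salt followed by elimination of dimethylamine (aldehyde α-methylenation). C1 is β to the carbonyl and has no leaving group, so it can neither epimerise nor eliminate.

Step 8
Reactants: 9 enal orthoester
Product: 10 C6 isobutyrate with free C5 hydroxyl (enal, C2/C3 acetonide and C4–OH as before)
Conditions: AcOH/H2O/THF (2:1:2), 0 °C → rt, short reaction time
Reagents that add atoms: water, O
Why: Acid hydrolysis of a cyclic orthoester via the dioxolan-2-ylium ion and its hemiorthoester, which collapses under stereoelectronic control to the axial ester and the equatorial alcohol. In the favoured chair O6 is axial and O5 equatorial, so the isobutyrate should land on C6; the acetonide survives this brief mild acid.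

Step 9
Reactants: 10 C6 isobutyrate, C5 alcohol
Product: 11 C5 acetate, C6 isobutyrate enal (C2/C3 acetonide, free tertiary C4–OH)
Conditions: Ac2O (1.5 equiv), pyridine, DMAP (5 mol%), CH2Cl2, 0 °C
Reagents that add atoms: acetic anhydride, CC(=O)OC(C)=O
Why: DMAP-catalysed acetylation of the secondary equatorial C5 hydroxyl; the tertiary axial C4 hydroxyl reacts far more slowly and stays free. Acetylating directly after step 8 leaves the O6→O5 acyl shift no time.

Step 10
Reactants: 12 3-hydroxy-3-methylbutan-2-one
Product: 13 3-(tert-butyldimethylsilyloxy)-3-methylbutan-2-one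
Conditions: TBSOTf (1.2 equiv), 2,6-lutidine (2 equiv), CH2Cl2, 0 °C → rt
Reagents that add atoms: tert-butyldimethylsilyl triflate, CC(C)(C)[Si](C)(C)OS(=O)(=O)C(F)(F)F
Why: Silyl triflate with a hindered weak base silylates the tertiary alcohol; 2,6-lutidine is too weak to promote enol silylation of the ketone.

Step 11
Reactants: 11 enal; 13 silyloxy ketone
Product: 15 (8S)-β-hydroxy ketone (C8–OH, C10 ketone, C11–OTBS; ring as in 11), via enol diisopinocampheylborinate 14 (not isolated)
Conditions: 13 (3 equiv), Ipc2BCl (3.3 equiv, whichever enantiomer delivers (8S)-15), Et3N (4 equiv), Et2O, 0 °C; then 11, −78 → −20 °C; H2O2, MeOH, pH 7 buffer, 0 °C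
Reagents that add atoms: none
Why: Boron aldol of a methyl ketone; enolisation is possible only on the methyl side, and the chiral ligands on boron are relied on to direct addition to the Si face of the aldehyde, which gives 8S. The enantiomer of Ipc2BCl is chosen so that its methyl-ketone enolate attacks this face, because C1 lies beyond the sp2 carbon C7 and cannot decide the outcome.

Step 12
Reactants: 15 β-hydroxy ketone; 16 isobutyraldehyde
Product: 17 (8S,10S)-C8 isobutyrate with free C10 hydroxyl (C11–OTBS; ring as in 11)
Conditions: 16 (6 equiv), SmI2 (0.3 equiv), THF, −10 °C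
Reagents that add atoms: none
Why: Evans–Tishchenko reduction: the samarium-bound hemiacetal of 15 with 16 delivers its hydride intramolecularly to the ketone through a chair-like bicyclic transition state. This gives the 1,3-anti alcohol (10S) and leaves the isobutyryl group on O8 in the same operation.

Step 13
Reactants: 17 acetonide
Product: 18 C2,C3-diol (C4–OH, C5–OAc, C6 and C8 isobutyrates, C10–OH, C11–OTBS)
Conditions: TFA/H2O (4:1), CH2Cl2, 0 °C
Reagents that add atoms: none
Why: Acid hydrolysis of the isopropylidene acetal; the esters, the allylic ester and the hindered tertiary silyl ether tolerate cold aqueous TFA, and no acyl group sits next to the liberated hydroxyls.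

Step 14
Reactants: 18 C2,C3-diol
Product: 20 C3 isobutyrate with free C2 hydroxyl (C11–OTBS; otherwise as the target), via C2/C3 cyclic methyl orthoisobutyrate 19 (not isolated)
Conditions: Me2CHC(OMe)3 (1.5 equiv), PPTS (10 mol%), CH2Cl2, rt; then 80% aq. AcOH, rt
Reagents that add atoms: trimethyl orthoisobutyrate, CC(C)C(OC)(OC)OC; water, O
Why: Orthoester exchange at the only cis-1,2-diol (O3/O4 are trans, the C10 hydroxyl is hindered and cannot chelate), then stereoelectronically controlled hydrolysis. O3 is axial and O2 equatorial in the favoured chair, so the ester should land on C3, as in step 8.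

Step 15
Reactants: 20 silyl ether
Product: 21 CNP0348997.1 (target)
Conditions: HF·pyridine, pyridine, THF, 0 °C → rt
Reagents that add atoms: none
Why: Fluoride cleavage of the tertiary silyl ether under buffered acidic conditions, which avoid the base-promoted acyl shifts (O3→O2, O8→O10) open to the tetraester.

## Compound list

1 | (1S,2R)-3-methylcyclohexa-3,5-diene-1,2-diol (toluene cis-dihydrodiol) | C1[C@H](O)[C@H](O)C(C)=CC=1 | starting material
2 | (3aR,7aS)-2,2,4-trimethyl-3a,7a-dihydro-1,3-benzodioxole | C1[C@H](OC2(C)C)[C@H](O2)C(C)=CC=1 | intermediate
3 | ethyl glyoxylate | CCOC(=O)C=O | starting material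
4 | oxa-bridged cycloadduct, C7 epimers (O–C7 bridge β across C1/C4, C2/C3 acetonide α) | CCOC(=O)C3[C@H]1[C@H](OC2(C)C)[C@H](O2)[C@@](C)(O3)C=C1 | intermediate
5 | bicyclic C5,C6-cis-diol (hydroxyls β) | CCOC(=O)C3[C@H]1[C@H](OC2(C)C)[C@H](O2)[C@@](C)(O3)[C@@H](O)[C@H]1O | intermediate
6 | bicyclic C5/C6 cyclic methyl orthoisobutyrate | CCOC(=O)C3[C@H]1[C@H](OC2(C)C)[C@H](O2)[C@@](C)(O3)[C@@H](OC4(OC)C(C)C)[C@H]1O4 | intermediate
7 | ring-opened ethyl ester (C1 β-CH2CO2Et, C4 β-OH) | CCOC(=O)C[C@H]1[C@H](OC2(C)C)[C@H](O2)[C@@](C)(O)[C@@H](OC3(OC)C(C)C)[C@H]1O3 | intermediate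
8 | aldehyde (C1 β-CH2CHO) | O=CC[C@H]1[C@H](OC2(C)C)[C@H](O2)[C@@](C)(O)[C@@H](OC3(OC)C(C)C)[C@H]1O3 | intermediate
9 | enal with C5/C6 orthoester | C=C(C=O)[C@H]1[C@H](OC2(C)C)[C@H](O2)[C@@](C)(O)[C@@H](OC3(OC)C(C)C)[C@H]1O3 | intermediate
10 | enal, C6 isobutyrate, C5 alcohol | C=C(C=O)[C@H]1[C@H](OC2(C)C)[C@H](O2)[C@@](C)(O)[C@@H](O)[C@H]1OC(=O)C(C)C | intermediate
11 | enal, C5 acetate, C6 isobutyrate | C=C(C=O)[C@H]1[C@H](OC2(C)C)[C@H](O2)[C@@](C)(O)[C@@H](OC(C)=O)[C@H]1OC(=O)C(C)C | intermediate
12 | 3-hydroxy-3-methylbutan-2-one | CC(=O)C(C)(C)O | starting material
13 | 3-(tert-butyldimethylsilyloxy)-3-methylbutan-2-one | CC(=O)C(C)(C)O[Si](C)(C)C(C)(C)C | intermediate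
14 | enol diisopinocampheylborinate of 13 (not isolated; one enantiomer, with the Ipc groups written without stereodescriptors) | C=C(OB(C1CC2CC(C1C)C2(C)C)C1CC2CC(C1C)C2(C)C)C(C)(C)O[Si](C)(C)C(C)(C)C | intermediate
15 | (8S)-β-hydroxy ketone | C=C([C@H]1[C@H](OC2(C)C)[C@H](O2)[C@@](C)(O)[C@@H](OC(C)=O)[C@H]1OC(=O)C(C)C)[C@H](CC(=O)C(C)(C)O[Si](C)(C)C(C)(C)C)O | intermediate
16 | isobutyraldehyde | CC(C)C=O | starting material
17 | (8S,10S)-C8 isobutyrate, C10 alcohol, C2/C3 acetonide | C=C([C@H]1[C@H](OC2(C)C)[C@H](O2)[C@@](C)(O)[C@@H](OC(C)=O)[C@H]1OC(=O)C(C)C)[C@H](C[C@H](O)C(C)(C)O[Si](C)(C)C(C)(C)C)OC(=O)C(C)C | intermediate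
18 | C2,C3-diol | C=C([C@H]1[C@H](O)[C@H](O)[C@@](C)(O)[C@@H](OC(C)=O)[C@H]1OC(=O)C(C)C)[C@H](C[C@H](O)C(C)(C)O[Si](C)(C)C(C)(C)C)OC(=O)C(C)C | intermediate
19 | C2/C3 cyclic methyl orthoisobutyrate (not isolated) | C=C([C@H]1[C@H](OC2(OC)C(C)C)[C@H](O2)[C@@](C)(O)[C@@H](OC(C)=O)[C@H]1OC(=O)C(C)C)[C@H](C[C@H](O)C(C)(C)O[Si](C)(C)C(C)(C)C)OC(=O)C(C)C | intermediate
20 | C11 silyl ether of the target (C3 isobutyrate, C2 alcohol) | C=C([C@H]1[C@H](O)[C@H](OC(=O)C(C)C)[C@@](C)(O)[C@@H](OC(C)=O)[C@H]1OC(=O)C(C)C)[C@H](C[C@H](O)C(C)(C)O[Si](C)(C)C(C)(C)C)OC(=O)C(C)C | intermediate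
21 | CNP0348997.1 | C=C([C@H]1[C@H](O)[C@H](OC(=O)C(C)C)[C@@](C)(O)[C@@H](OC(C)=O)[C@H]1OC(=O)C(C)C)[C@H](C[C@H](O)C(C)(C)O)OC(=O)C(C)C | target

## Step count and least certain steps

Total step count: 15. Longest linear sequence: 14 steps (steps 1–9 and 11–15 from 1); step 10 is the one-step side branch.

Step 2 (key step). What may go wrong is that [4+2] dimerisation or aromatisation of the diene outruns addition of a moderately reactive carbonyl dienophile, or that regiocontrol leaks. Fallback: starting from 2, a more electrophilic carbonyl dienophile, diethyl oxomalonate, should add at or near room temperature to give the gem-diester cycloadduct F1. Dealkoxycarbonylation of F1 under Krapcho conditions (LiCl, wet DMSO, heat) removes one ester and rejoins the route at 4 as the same C7 epimer mixture.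

Step 11. What may go wrong is insufficient π-facial discrimination at the aldehyde, since control rests on the boron ligands alone and the ketone is bulky, together with consumption of enolate by the free C4 hydroxyl. Fallback: starting from 13, TMSOTf/Et3N gives the trimethylsilyl enol ether F2. A catalyst-controlled Mukaiyama aldol of F2 with 11 under a chiral oxazaborolidinone Lewis acid (prepared from N-tosyltryptophan and butylboronic acid, enantiomer chosen for Si-face addition) gives the O8-trimethylsilyl aldol F3. Mild acid (citric acid, MeOH) removes the trimethylsilyl group and rejoins the route at 15.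

Step 12. What may go wrong is slow hydride transfer to a ketone flanked by the quaternary silyloxy carbon, which gives room for retro-aldol cleavage or a Lewis-acid-promoted O8→O10 acyl shift. Fallback: starting from 15, hydroxyl-directed anti reduction with Me4NBH(OAc)3 (AcOH/MeCN, −30 °C) gives the anti-1,3-diol F4. Selective acylation of the less hindered allylic O8 (isobutyryl chloride, 2,4,6-collidine, −40 °C; O10 is neopentylic) rejoins the route at 17.

Step 14. What may go wrong is leakage of the acyl group to O10 through a mixed acyclic orthoester, or erosion of the axial preference by an acid-promoted O3→O2 shift during opening. Fallback: starting from 17, TBSOTf/2,6-lutidine caps O10 to give the bis-silyl ether F5. Cold aqueous TFA then gives the C2,C3-diol F6; orthoester exchange gives the cyclic orthoester F7, which is hydrolysed in the same flask to the C3 isobutyrate F8. HF·pyridine removes both silyl ethers from F8 and rejoins the route at 21.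

Step 6. What may go wrong is over-reduction to the primary alcohol, or hydride attack on the orthoester once it is activated by the Lewis-acidic aluminium. Fallback: starting from 7, full reduction with LiAlH4 (THF, 0 °C), to which orthoesters are inert, gives the primary alcohol F9. Oxidation with Dess–Martin periodinane buffered by NaHCO3 rejoins the route at 8.

## Further compounds

F1 | step 2 | gem-diester cycloadduct (diethyl ester at C7, otherwise as 4) | CCOC(=O)C3(C(=O)OCC)[C@H]1[C@H](OC2(C)C)[C@H](O2)[C@@](C)(O3)C=C1
F2 | step 11 | trimethylsilyl enol ether of 13 | C=C(O[Si](C)(C)C)C(C)(C)O[Si](C)(C)C(C)(C)C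
F3 | step 11 | O8-trimethylsilyl ether of 15 | C=C([C@H]1[C@H](OC2(C)C)[C@H](O2)[C@@](C)(O)[C@@H](OC(C)=O)[C@H]1OC(=O)C(C)C)[C@H](CC(=O)C(C)(C)O[Si](C)(C)C(C)(C)C)O[Si](C)(C)C
F4 | step 12 | (8S,10S)-anti-1,3-diol | C=C([C@H]1[C@H](OC2(C)C)[C@H](O2)[C@@](C)(O)[C@@H](OC(C)=O)[C@H]1OC(=O)C(C)C)[C@H](C[C@H](O)C(C)(C)O[Si](C)(C)C(C)(C)C)O
F5 | step 14 | O10,O11-bis(tert-butyldimethylsilyl) ether of the acetonide | C=C([C@H]1[C@H](OC2(C)C)[C@H](O2)[C@@](C)(O)[C@@H](OC(C)=O)[C@H]1OC(=O)C(C)C)[C@H](C[C@H](O[Si](C)(C)C(C)(C)C)C(C)(C)O[Si](C)(C)C(C)(C)C)OC(=O)C(C)C
F6 | step 14 | bis-silylated C2,C3-diol | C=C([C@H]1[C@H](O)[C@H](O)[C@@](C)(O)[C@@H](OC(C)=O)[C@H]1OC(=O)C(C)C)[C@H](C[C@H](O[Si](C)(C)C(C)(C)C)C(C)(C)O[Si](C)(C)C(C)(C)C)OC(=O)C(C)C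
F7 | step 14 | bis-silylated C2/C3 cyclic methyl orthoisobutyrate | C=C([C@H]1[C@H](OC2(OC)C(C)C)[C@H](O2)[C@@](C)(O)[C@@H](OC(C)=O)[C@H]1OC(=O)C(C)C)[C@H](C[C@H](O[Si](C)(C)C(C)(C)C)C(C)(C)O[Si](C)(C)C(C)(C)C)OC(=O)C(C)C
F8 | step 14 | bis-silylated C3 isobutyrate | C=C([C@H]1[C@H](O)[C@H](OC(=O)C(C)C)[C@@](C)(O)[C@@H](OC(C)=O)[C@H]1OC(=O)C(C)C)[C@H](C[C@H](O[Si](C)(C)C(C)(C)C)C(C)(C)O[Si](C)(C)C(C)(C)C)OC(=O)C(C)C
F9 | step 6 | primary alcohol (C1 β-CH2CH2OH, otherwise as 7) | OCC[C@H]1[C@H](OC2(C)C)[C@H](O2)[C@@](C)(O)[C@@H](OC3(OC)C(C)C)[C@H]1O3
A1 | alternative 1 | L-arabinose | O=C[C@H](O)[C@@H](O)[C@@H](O)CO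
A2 | alternative 1 | open-chain diene ester | C=C(C(=O)OC)[C@H](O[Si](C)(C)C(C)(C)C)[C@H](OCc1ccccc1)[C@@](C)(OCc1ccccc1)[C@@H](O)C=C
A3 | alternative 1 | cyclohexene carboxylate with C2–C5 set | C1(C(=O)OC)[C@H](O[Si](C)(C)C(C)(C)C)[C@H](OCc2ccccc2)[C@@](C)(OCc2ccccc2)[C@@H](O)C=1
A4 | alternative 2 | acyclic triene | C=C(C(=O)OCC)[C@@H](C=C)[C@@H]1OC(C)(C)O[C@@H]1[C@](C)(O)C=C
A5 | alternative 2 | cyclohexane triol acetonide with all six ring stereocentres | C=C([C@H]1[C@H](O)[C@H](O)[C@@](C)(O)[C@@H](OC2(C)C)[C@H]1O2)C(=O)OCC
A6 | alternative 3 | 6-methyl-2-pyrone | CC1=CC=CC(=O)O1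
A7 | alternative 3 | 2,2-dimethyl-1,3-dioxole | CC1(C)OC=CO1
A8 | alternative 3 | endo bicyclic lactone acetonide | O=C3[C@H]1[C@H](OC2(C)C)[C@H](O2)[C@@](C)(O3)C=C1
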